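The route rests on disconnecting the cyclopentane ring of the hydroazulene at two bonds, C1–C2 and C3a–C8a (azulene locants of the target). This leaves a three-carbon 2-oxyallyl unit (C2–C3–C3a, oxygen on the central carbon) facing the 1,1-disubstituted alkene C8a=C1. The key step is an intramolecular (3+2) cycloaddition of an oxyallyl cation, generated from an acyclic (R,Z)-configured α-chloroketone, that closes the five- and seven-membered rings and the quaternary C8a in one operation. The C4 silyloxy stereocentre, set by allylation, controls the new centres, and C3a remains epimerizable. Chelation-controlled isopropyl addition and esterification finish the synthesis.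

Key step: step 8

Remark: locants in the text are the azulene locants of the target (C1, C2 = ring CH2 groups; C3 = carbinol carbon; C3a = ring-fusion CH; C4 = ester-bearing carbon; C5=C6 = ring alkene; C8a = methyl-bearing quaternary carbon). (+)-B-Allyldiisopinocampheylborane is taken as the commercial pentane solution.

Step 1
Reactants: 1 but-2-yn-1-ol
Product: 3 (Z)-3-iodobut-2-en-1-ol, via cyclic alkenylaluminate 2 (not isolated)
Conditions: NaAlH2(OCH2CH2OMe)2 (Red-Al), THF, 0 °C to rt; then I2, −78 to 0 °C
Reagents that add atoms: iodine, II; Red-Al, [Na+].[AlH2-](OCCOC)OCCOC (retained only in 2)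
Why: Hydroxyl-directed trans-hydroalumination of the propargylic alcohol places aluminium on C3 cis to the CH2O group, and iodinolysis of the C–Al bond with retention should give the Z-iodoalkene.

Step 2
Reactants: 3 (Z)-3-iodobut-2-en-1-ol; 4 4-bromo-2-methylbut-1-ene
Product: 6 (Z)-3,6-dimethylhepta-2,6-dien-1-ol, via alkylzinc bromide 5 (not isolated)
Conditions: 4, Zn dust, LiCl, THF, 40 °C; then 3, PdCl2(dppf) (5 mol %), THF, 50 °C
Reagents that add atoms: zinc, [Zn] (retained only in 5)
Why: Negishi coupling, in which oxidative addition of the alkenyl iodide to zerovalent palladium, transmetalation and reductive elimination all proceed with retention, so the new chain should end cis to CH2OH (Z).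

Step 3
Reactants: 6 (Z)-3,6-dimethylhepta-2,6-dien-1-ol
Product: 7 (Z)-3,6-dimethylhepta-2,6-dienal
Conditions: 2,2,6,6-tetramethylpiperidin-1-oxyl (TEMPO, 10 mol %), PhI(OAc)2, CH2Cl2, rt
Reagents that add atoms: none
Why: Oxoammonium (TEMPO) oxidation of the primary allylic alcohol stops at the aldehyde under near-neutral conditions that should not isomerize the Z-enal.

Step 4
Reactants: 7 (Z)-3,6-dimethylhepta-2,6-dienal
Product: 9 (R,Z)-6,9-dimethyldeca-1,5,9-trien-4-ol, via diisopinocampheylborinate 8 (not isolated)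
Conditions: (+)-Ipc2B(allyl), Et2O, −78 °C; then NaOH, H2O2, 0 °C to rt
Reagents that add atoms: (+)-B-allyldiisopinocampheylborane, C=CCB([C@H]1C[C@H]2C[C@@H]([C@@H]1C)C2(C)C)[C@H]1C[C@H]2C[C@@H]([C@@H]1C)C2(C)C
Why: Brown allylation through a closed chair transition state, in which the (+)-reagent (from (−)-α-pinene) should deliver allyl to the Re face of the aldehyde and set the carbinol as R, the centre that becomes C4 of the target.

Step 5
Reactants: 9 (R,Z)-6,9-dimethyldeca-1,5,9-trien-4-ol
Product: 10 (R,Z)-tert-butyl[(6,9-dimethyldeca-1,5,9-trien-4-yl)oxy]dimethylsilane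
Conditions: tert-butyldimethylsilyl chloride, imidazole, DMF, rt
Reagents that add atoms: tert-butyldimethylsilyl chloride, CC(C)(C)[Si](C)(C)Cl
Why: Silylation of the secondary alcohol, which blocks O-alkylation by the later chloroketone and supplies the steric control element for step 8.

Step 6
Reactants: 10 (R,Z)-tert-butyl[(6,9-dimethyldeca-1,5,9-trien-4-yl)oxy]dimethylsilane
Product: 11 (R,Z)-4-[(tert-butyldimethylsilyl)oxy]-6,9-dimethyldeca-5,9-dien-2-one
Conditions: PdCl2 (10 mol %), CuCl, O2 (1 atm), DMF/H2O, rt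
Reagents that add atoms: water, O
Why: Tsuji–Wacker oxidation, in which Markovnikov hydroxypalladation of the monosubstituted terminal alkene should give the methyl ketone while the 1,1-disubstituted and trisubstituted alkenes react far more slowly.

Step 7
Reactants: 11 (R,Z)-4-[(tert-butyldimethylsilyl)oxy]-6,9-dimethyldeca-5,9-dien-2-one
Product: 13 (R,Z)-4-[(tert-butyldimethylsilyl)oxy]-1-chloro-6,9-dimethyldeca-5,9-dien-2-one, via trimethylsilyl enol ether 12 (not isolated)
Conditions: LiN(SiMe3)2, Me3SiCl, THF, −78 °C; then N-chlorosuccinimide, THF, −78 to 0 °C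
Reagents that add atoms: chlorotrimethylsilane, C[Si](C)(C)Cl (retained only in 12); N-chlorosuccinimide, O=C1CCC(=O)N1Cl
Why: Kinetic deprotonation at the methyl group with in situ silylation gives the less substituted enol ether, and its electrophilic chlorination should give the chloromethyl ketone regiospecifically without touching the unactivated alkenes.

Step 8
Reactants: 13 (R,Z)-4-[(tert-butyldimethylsilyl)oxy]-1-chloro-6,9-dimethyldeca-5,9-dien-2-one
Product: 15 (3aS,4S,8aS)-4-[(tert-butyldimethylsilyl)oxy]-6,8a-dimethyl-1,2,4,7,8,8a-hexahydroazulen-3(3aH)-one, via oxyallyl cation 14 (not isolated)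
Conditions: i-Pr2NEt, (CF3)2CHOH, 0.01 M, 0 °C to rt
Reagents that add atoms: none
Why: Proposed new method: the hindered amine enolizes 13 toward C3a and the fluorinated alcohol ionizes the allylic C–Cl bond to the oxyallyl cation 14, whose termini C2 and C3a add across the pendant 1,1-disubstituted alkene in a concerted, asynchronous (3+2) event (C1–C2 bonding ahead, the developing tertiary cation at C8a collapsing onto C3a) that forms the C1–C2 and C3a–C8a bonds together. The closest known reactions are the (4+3) and (3+2) cycloadditions of oxyallyl cations made from α-halo ketones with amine base in fluorinated alcohols (dienes, indoles, styrenes) and their intramolecular (4+3) variants, whereas an unactivated alkene on a five-atom tether has not been used. The cyclopentanone closes by the (3+2) union itself and the cycloheptene closes as the tether ring through the C3a–C8a bond (7-exo with respect to the alkene), the Z C5=C6 bond holding the two ends within reach. C8a is set relative to C4, because allylic strain keeps H4 eclipsed with the oxyallyl plane, the tether reaches the face anti to the silyloxy group and a chair-like forming seven-membered ring places the methyl anti to H3a (trans fusion); C3a is set in the same event and, being α to the new ketone, can also equilibrate to the trans-fused isomer under the basic conditions. The step needs periselectivity for the remote alkene over the nearer trisubstituted one (which cannot span both termini and is kept away by the W-shaped oxyallyl) and C- over O-closure, and high dilution suppresses dimerization.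

Step 9
Reactants: 15 (3aS,4S,8aS)-4-[(tert-butyldimethylsilyl)oxy]-6,8a-dimethyl-1,2,4,7,8,8a-hexahydroazulen-3(3aH)-one
Product: 16 (3aS,4S,8aS)-4-hydroxy-6,8a-dimethyl-1,2,4,7,8,8a-hexahydroazulen-3(3aH)-one
Conditions: HF·pyridine, THF/pyridine, 0 °C to rt
Reagents that add atoms: none
Why: Fluoride-driven Si–O cleavage under buffered, non-basic conditions should free the C4 hydroxyl without retro-aldol opening or β-elimination.

Step 10
Reactants: 16 (3aS,4S,8aS)-4-hydroxy-6,8a-dimethyl-1,2,4,7,8,8a-hexahydroazulen-3(3aH)-one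
Product: 18 (3R,3aS,4S,8aS)-6,8a-dimethyl-3-(propan-2-yl)-1,2,3,3a,4,7,8,8a-octahydroazulene-3,4-diol, via chloromagnesium alkoxide 17 (not isolated)
Conditions: i-PrMgCl (3.5 equiv), LaCl3·2LiCl, THF, −78 to −20 °C
Reagents that add atoms: isopropylmagnesium chloride, CC(C)[Mg]Cl
Why: Chelation-controlled Grignard 1,2-addition promoted by LaCl3·2LiCl, in which the C4 alkoxide ties the carbonyl oxygen into a six-membered chelate and isopropyl should attack C3 from the open face syn to H3a and anti to the angular methyl, giving the 3R tertiary alcohol.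

Step 11
Reactants: 18 (3R,3aS,4S,8aS)-6,8a-dimethyl-3-(propan-2-yl)-1,2,3,3a,4,7,8,8a-octahydroazulene-3,4-diol; 19 4-acetoxybenzoyl chloride
Product: 20 (3R,3aS,4S,8aS)-3-hydroxy-6,8a-dimethyl-3-(propan-2-yl)-1,2,3,3a,4,7,8,8a-octahydroazulen-4-yl 4-acetoxybenzoate
Conditions: Et3N, 4-(dimethylamino)pyridine (DMAP), CH2Cl2, 0 °C to rt
Reagents that add atoms: none
Why: DMAP-catalysed acylation should be selective for the secondary allylic alcohol over the hindered tertiary one.

Step 12
Reactants: 20 (3R,3aS,4S,8aS)-3-hydroxy-6,8a-dimethyl-3-(propan-2-yl)-1,2,3,3a,4,7,8,8a-octahydroazulen-4-yl 4-acetoxybenzoate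
Product: 21 (3R,3aS,4S,8aS)-3-hydroxy-6,8a-dimethyl-3-(propan-2-yl)-1,2,3,3a,4,7,8,8a-octahydroazulen-4-yl 4-hydroxybenzoate (CNP0323098.1)
Conditions: pyrrolidine, CH2Cl2, 0 °C
Reagents that add atoms: none
Why: Aminolysis of the aryl acetate is much faster than attack on the hindered alkyl benzoate, so the phenol should be freed selectively.

Compound list
1 | but-2-yn-1-ol | CC#CCO | starting material
2 | sodium 2,2-bis(2-methoxyethoxy)-3-methyl-2,5-dihydro-1,2-oxaluminol-2-uide (cyclic Z-alkenylaluminate) | CC1=CCO[Al-]1(OCCOC)OCCOC.[Na+] | intermediate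
3 | (Z)-3-iodobut-2-en-1-ol | C/C(I)=C/CO | intermediate
4 | 4-bromo-2-methylbut-1-ene | CC(=C)CCBr | starting material
5 | (3-methylbut-3-en-1-yl)zinc bromide | CC(=C)CC[Zn]Br | intermediate
6 | (Z)-3,6-dimethylhepta-2,6-dien-1-ol | OC/C=C(/C)CCC(C)=C | intermediate
7 | (Z)-3,6-dimethylhepta-2,6-dienal | O=C/C=C(/C)CCC(C)=C | intermediate
8 | (R,Z)-6,9-dimethyldeca-1,5,9-trien-4-yl diisopinocampheylborinate | C=CC[C@@H](OB([C@H]1C[C@H]2C[C@@H]([C@@H]1C)C2(C)C)[C@H]1C[C@H]2C[C@@H]([C@@H]1C)C2(C)C)/C=C(/C)CCC(C)=C | intermediate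
9 | (R,Z)-6,9-dimethyldeca-1,5,9-trien-4-ol | C=CC[C@@H](O)/C=C(/C)CCC(C)=C | intermediate
10 | (R,Z)-tert-butyl[(6,9-dimethyldeca-1,5,9-trien-4-yl)oxy]dimethylsilane | C=CC[C@@H](O[Si](C)(C)C(C)(C)C)/C=C(/C)CCC(C)=C | intermediate
11 | (R,Z)-4-[(tert-butyldimethylsilyl)oxy]-6,9-dimethyldeca-5,9-dien-2-one | CC(=O)C[C@@H](O[Si](C)(C)C(C)(C)C)/C=C(/C)CCC(C)=C | intermediate
12 | (R,Z)-tert-butyl{[6,9-dimethyl-2-(trimethylsilyloxy)deca-1,5,9-trien-4-yl]oxy}dimethylsilane | C=C(O[Si](C)(C)C)C[C@@H](O[Si](C)(C)C(C)(C)C)/C=C(/C)CCC(C)=C | intermediate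
13 | (R,Z)-4-[(tert-butyldimethylsilyl)oxy]-1-chloro-6,9-dimethyldeca-5,9-dien-2-one | ClCC(=O)C[C@@H](O[Si](C)(C)C(C)(C)C)/C=C(/C)CCC(C)=C | intermediate
14 | (S)-4-[(tert-butyldimethylsilyl)oxy]-6,9-dimethyl-2-oxidodeca-2,5,9-trien-1-ylium (W-shaped oxyallyl cation, Z at C5=C6) | [CH2+]/C([O-])=C/[C@@H](O[Si](C)(C)C(C)(C)C)/C=C(/C)CCC(C)=C | intermediate
15 | (3aS,4S,8aS)-4-[(tert-butyldimethylsilyl)oxy]-6,8a-dimethyl-1,2,4,7,8,8a-hexahydroazulen-3(3aH)-one | CC1=C[C@H](O[Si](C)(C)C(C)(C)C)[C@@H]2[C@@](C)(CC1)CCC2=O | intermediate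
16 | (3aS,4S,8aS)-4-hydroxy-6,8a-dimethyl-1,2,4,7,8,8a-hexahydroazulen-3(3aH)-one | CC1=C[C@H](O)[C@@H]2[C@@](C)(CC1)CCC2=O | intermediate
17 | chloromagnesium (3aS,4S,8aS)-6,8a-dimethyl-3-oxo-1,2,3,3a,4,7,8,8a-octahydroazulen-4-olate | CC1=C[C@H](O[Mg]Cl)[C@@H]2[C@@](C)(CC1)CCC2=O | intermediate
18 | (3R,3aS,4S,8aS)-6,8a-dimethyl-3-(propan-2-yl)-1,2,3,3a,4,7,8,8a-octahydroazulene-3,4-diol | CC1=C[C@H](O)[C@@H]2[C@@](C)(CC1)CC[C@@]2(O)C(C)C | intermediate
19 | 4-acetoxybenzoyl chloride | CC(=O)Oc1ccc(cc1)C(Cl)=O | starting material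
20 | (3R,3aS,4S,8aS)-3-hydroxy-6,8a-dimethyl-3-(propan-2-yl)-1,2,3,3a,4,7,8,8a-octahydroazulen-4-yl 4-acetoxybenzoate | CC1=C[C@H](OC(=O)c2ccc(OC(C)=O)cc2)[C@@H]2[C@@](C)(CC1)CC[C@@]2(O)C(C)C | intermediate
21 | (3R,3aS,4S,8aS)-3-hydroxy-6,8a-dimethyl-3-(propan-2-yl)-1,2,3,3a,4,7,8,8a-octahydroazulen-4-yl 4-hydroxybenzoate | CC1=C[C@H](OC(=O)c2ccc(O)cc2)[C@@H]2[C@@](C)(CC1)CC[C@@]2(O)C(C)C | target

Total step count: 12. Longest linear sequence: 12 steps (1 to 21; 4 and 19 enter in single steps).

Steps most likely to fail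

Step 8 (Proposed new method). What may go wrong: capture of the oxyallyl cation by the nearer trisubstituted alkene or by the solvent, closure through oxygen instead of carbon, β-elimination of the silyloxy group from the enolate, or formation of C8a with the wrong sense relative to C4. The fallback uses known chemistry, sets out from 4 and returns to the route at 16; it takes the five-membered ring from a cyclopentenone instead of building it by cycloaddition. Compound 4 is converted with Mg in THF into (3-methylbut-3-en-1-yl)magnesium bromide F1. Copper-catalysed asymmetric conjugate addition of F1 to 3-methylcyclopent-2-en-1-one (Cu(OTf)2 with a chiral N-heterocyclic carbene ligand, Et2O, −30 °C, ligand antipode chosen for the S centre) should give bromomagnesium (S)-3-methyl-3-(3-methylbut-3-en-1-yl)cyclopent-1-en-1-olate F2. F2 is trapped in the same flask with acrolein at −78 °C (Zimmerman–Traxler transition state of the E-enolate, approach anti to the larger side chain) to give the anti aldol (2S,3S)-2-[(1S)-1-hydroxyprop-2-en-1-yl]-3-methyl-3-(3-methylbut-3-en-1-yl)cyclopentan-1-one F3. Ring-closing metathesis of F3 with the second-generation Grubbs catalyst, RuCl2(=CHPh)(H2IMes)(PCy3), in CH2Cl2 at 40 °C closes the trisubstituted cycloheptene and gives 16.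

Step 10. What may go wrong: retro-aldol opening of the metal aldolate, enolization, or reduction of the ketone by β-hydride transfer from the secondary Grignard reagent, with erosion of facial control. The fallback sets out from 15 and returns at 18. The silyl-protected ketone 15 is treated with 2-propenylmagnesium bromide and anhydrous CeCl3 (THF, −78 °C); this less basic sp2 nucleophile cannot transfer a β-hydride, and the substrate cannot undergo retro-aldol. The expected product is (3S,3aS,4S,8aS)-4-[(tert-butyldimethylsilyl)oxy]-6,8a-dimethyl-3-(prop-1-en-2-yl)-1,2,3,3a,4,7,8,8a-octahydroazulen-3-ol F4. The 1,1-disubstituted alkene of F4 is hydrogenated selectively with RhCl(PPh3)3 and H2 (benzene, rt; the trisubstituted ring alkene is much slower) to give (3R,3aS,4S,8aS)-4-[(tert-butyldimethylsilyl)oxy]-6,8a-dimethyl-3-(propan-2-yl)-1,2,3,3a,4,7,8,8a-octahydroazulen-3-ol F5. Bu4NF in THF then removes the silyl group and gives 18.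

Step 2. What may go wrong: slow transmetalation of the alkylzinc reagent in the presence of the free hydroxyl, β-hydride elimination from the alkylpalladium intermediate, and protodeiodination or partial loss of the Z geometry. The fallback sets out from 4 and returns at 6. Alkylation of lithium acetylide–ethylenediamine complex with 4 (DMSO, rt) gives 2-methylhex-1-en-5-yne F6. Deprotonation with n-BuLi and quenching with methyl chloroformate gives methyl 6-methylhept-6-en-2-ynoate F7. Syn-carbocupration with Me2CuLi (THF, −78 °C) and protonation with retention gives methyl (Z)-3,6-dimethylhepta-2,6-dienoate F8. i-Bu2AlH (CH2Cl2, −78 °C) reduces F8 to 6.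

Further compounds
F1 | step 8 | (3-methylbut-3-en-1-yl)magnesium bromide | CC(=C)CC[Mg]Br
F2 | step 8 | bromomagnesium (S)-3-methyl-3-(3-methylbut-3-en-1-yl)cyclopent-1-en-1-olate | Br[Mg]OC1=C[C@@](C)(CCC(C)=C)CC1
F3 | step 8 | (2S,3S)-2-[(1S)-1-hydroxyprop-2-en-1-yl]-3-methyl-3-(3-methylbut-3-en-1-yl)cyclopentan-1-one | C=C[C@H](O)[C@@H]1[C@@](C)(CCC(C)=C)CCC1=O
F4 | step 10 | (3S,3aS,4S,8aS)-4-[(tert-butyldimethylsilyl)oxy]-6,8a-dimethyl-3-(prop-1-en-2-yl)-1,2,3,3a,4,7,8,8a-octahydroazulen-3-ol | CC1=C[C@H](O[Si](C)(C)C(C)(C)C)[C@@H]2[C@@](C)(CC1)CC[C@@]2(O)C(C)=C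
F5 | step 10 | (3R,3aS,4S,8aS)-4-[(tert-butyldimethylsilyl)oxy]-6,8a-dimethyl-3-(propan-2-yl)-1,2,3,3a,4,7,8,8a-octahydroazulen-3-ol | CC1=C[C@H](O[Si](C)(C)C(C)(C)C)[C@@H]2[C@@](C)(CC1)CC[C@@]2(O)C(C)C
F6 | step 2 | 2-methylhex-1-en-5-yne | C=C(C)CCC#C
F7 | step 2 | methyl 6-methylhept-6-en-2-ynoate | COC(=O)C#CCCC(C)=C
F8 | step 2 | methyl (Z)-3,6-dimethylhepta-2,6-dienoate | COC(=O)/C=C(/C)CCC(C)=C
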